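## Structural features

The target is a germacranolide: a ten-membered carbocycle (C1–C10) trans-fused at C7–C8 to an α-methylene-γ-butyrolactone (C11–C13, ring oxygen on C8). The ring holds two trisubstituted olefins, C1=C10 (E, methyl C14 on C10) and C4=C5 (ring-trans, CIP Z, acyloxymethyl C15 on C4 cis to C6). C6 (free allylic alcohol, R), C7 (S) and C8 (S) are contiguous; in the open chain C5–C9 the C6–O, C7–C11 and C8–O bonds are all syn. C15 carries an (E)-4-hydroxy-2-methylbut-2-enoate ester. The fragile groups are the α-methylene lactone (Michael acceptor), the allylic enoate ester, the 1(10),4-diene (acid-promoted transannular cyclisation, Cope rearrangement on heating) and the free C6 hydroxyl, which can translactonise under base. The real difficulty is closing the strained ring with both olefins ring-trans while the C6–C8 triad is in place, and telling four hydroxyl functions apart. The key step exploits the homoallylic alcohol array O–C8–C9–C10=C1: the C9–C10 bond and the E olefin are made together from a C8–C9 epoxide and a C1≡C10 methyl alkyne.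

## Logic of the disconnections

**C15–O ester.** 36 is traced through its bis-silyl ether 35 to 30 and 34 by cutting the acyl–O15 bond. The side chain is an allylic, conjugated ester that would not survive zerovalent nickel or the organometallic steps, so it goes on last. This removes five carbons and one olefin. The demand is that only O15 is free at that point, so O6 must carry a silyl group that outlasts the one on O15, and the last desilylation must spare lactone, ester and diene.

**Lactone C12–O8.** 30 and 29 are traced to 26 and then 25 by cutting the lactone C–O bond and lowering C12 to the alcohol level. A Michael-accepting lactone cannot pass through a phosphine/nickel/borane step, whereas a protected 2-methylene-1,4-diol can. The gain is that O8 becomes the free homoallylic alcohol that the key step delivers. The demand is that C12–OH is the only oxidisable allylic alcohol at lactonisation, and that its protecting group leaves orthogonally to silyl ethers.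

**C9–C10 (key).** 25 is cut to 24. One cut opens the ring, turns the E olefin into an alkyne and the C8 carbinol into an epoxide, and leaves an open chain with no ring strain. The demand is a reductive alkyne–epoxide coupling that bonds at C10 rather than C1 and beats oligomerisation; it creates no stereocentre.

**Epoxide and C8.** 24 goes back to 23 (O6–Si), to chlorohydrin 22 (C9–O), to ketone 21 (C8–H) and to 20 (C8–C9). The free C6 hydroxyl directs the creation of C8 (1,3-syn), and the two secondary hydroxyls are then told apart automatically: O8 closes the epoxide and O6 is silylated. The demand is a single addition of a one-carbon nucleophile to the amide without disturbing C7, which is allylic and α to a carbonyl.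

**C6–C7 aldol.** 20 comes from 19, and 19 from 17 and 9. This is the convergent cut: it separates the stereotriad from the C1–C6 chain and sets C6 and C7 in one auxiliary-controlled step. The demand is α-selective, syn-selective reaction of a dienolate.

**Imide.** 17 is cut at N–acyl to 14 and 15; 14 at C7–C8 (carboxylation of 13) to 12; 12 at its ether bond to 10 and 11. Each piece is commercial or one step away. The demand is that the β,γ-double bond does not move into conjugation.

**Enal.** 9 is cut at C5–C6 (formylation of 8) to 7 and 6; 6 at C3–C4 and C5–I to 3 and 4; 4 comes from 2 and 2 from 1. Anti-carbometalation fixes the C4=C5 geometry once and for all. The demand is anti addition and retention in the two later metal–carbon exchanges.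

**Side chain.** 34 comes from 33, which is cut at its C=C bond to 31 and 32. The demand is E selectivity.

## Other disconnections considered

**Alternative 1:** The cut runs through C7–C8, C11–C12 and C12–O8 at once and leads to the open-chain allenyl aldehyde A1, in which only C6 is stereogenic. In the forward sense Mo(CO)6 in DMSO, or Ru3(CO)12 under CO, would join the C8 aldehyde, the allene π bond next to C6 and one CO in a hetero-Pauson–Khand reaction. The product A2 is the same compound as 29.
- In favour: three bonds, the lactone, its methylene and the ring would arise in one operation. C12 needs neither a PMB group nor an oxidation. On step economy after ring closure this alternative is better (two steps fewer), and it is also better in the number of stereocentres that must be built into the open chain.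
- Against: the closure must create C7 and C8 with only C6 to steer them, so the trans fusion rests on an untested transannular bias, whereas the chosen closure forms no stereocentre. The carbonyl–allene version is known for five- and six-membered ring fusion only, so in precedent the two plans are equal: both go beyond known chemistry. The metallacycle must form across a ten-atom tether against allene oligomerisation, and the C8 aldehyde of A1, next to the C9 methylene and the C10 olefin, can slip into conjugation.

**Alternative 2:** The C6–C7 bond is cut, with the C11=C13 olefin moved back to C7=C11 and C6 joined through oxygen to C13. This gives the thirteen-membered propargylic allylic ether A3. Butyllithium would remove a C6 proton and the carbanion would attack C7 in a [2,3]-Wittig rearrangement, contracting the ring to the cyclodecenynol A4.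
- In favour: ring contractions of this kind are an established entry to ten-membered carbocycles of this family, so in precedent this alternative is better than the chosen plan. A thirteen-membered ether is much easier to close than a ten-membered carbocycle. The two PMB ethers of A4 would fall together to the same kind of 2-methylene-1,4-diol as 26, where the plans are equal.
- Against: A4 has a C4≡C5 triple bond and no C15. A hydroxymethyl group must still be placed on C4 with the right geometry on a strained cycloalkenyne (hydroalumination, iodination, carbonylation or coupling; at least three steps). C6 and C7 are created in the contraction from C8 and the C7=C11 geometry alone, while the chosen plan fixes them with an auxiliary before cyclisation. The step is strongly basic on a substrate with several allylic protons. Step economy is lower.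

**Alternative 3:** The C5–C6 bond is cut to the trans-lactone A5, which carries a C6 aldehyde and a C5 alkenyl iodide. CrCl2 with catalytic NiCl2 would form the C5 alkenylchromium species and add it to the aldehyde (Nozaki–Hiyama–Kishi), giving A6.
- In favour: the reaction is chemoselective, tolerates the lactone and is an established medium-ring closure, so in reliability of the ring-closing reaction type it is better than the chosen plan. C7 and C8 sit on a five-membered ring where trans is the stable arrangement. The C4=C5 geometry is carried in from the iodide; on olefin control the plans are equal, since both set each ring olefin stereospecifically.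
- Against: C6 is created in the macrocyclisation with no dependable control element. A large excess of a toxic chromium salt is needed. The lactone of A6 is saturated, so the methylene must be added later by enolate chemistry next to the C6 oxygen, and the C15 PMB group must be exchanged. The overall step count is about equal to the chosen plan, but stereocontrol at C6 is worse.

Key step: step 13

**Remarks and assumptions**
- Germacrane numbering is used for C1–C15 throughout. The configurations of 24, 25 and 36 were compared centre by centre and agree spatially at C6, C7, C8 and at both olefins. Only the CIP descriptors change with the substituents: C7 is S in 19–23, R in 24–35 and S in 36; C8 is R in 22–24 and S from 25 on.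
- Two changes to the way 24 is reached: the alkenylmagnesium intermediate 5 is trapped with iodine and formylated only after silylation, because a free (Z)-γ-hydroxy enal would close to its lactol; and C6–C8 are set by an auxiliary-controlled aldol and a hydroxyl-directed reduction, because an aldol of a malate dianion would fix C7 and C8 but leave C6 uncontrolled.
- 31, 32 and the reagents on the Conditions lines are taken to be commercial.

## Route

**Step 1**
Reactants: 1 pent-3-yn-1-ol
Product: 2 5-bromopent-2-yne
Conditions: CBr4, PPh3, CH2Cl2, 0 °C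
Reagents that add atoms: carbon tetrabromide, BrC(Br)(Br)Br
Why: Appel bromination of a primary alcohol under neutral conditions; the internal alkyne is inert and no stereocentre is involved.

**Step 2**
Reactants: 2 5-bromopent-2-yne; 3 prop-2-yn-1-ol
Product: 6 (2Z)-3-iodo-2-(pent-3-yn-1-yl)prop-2-en-1-ol, via pent-3-yn-1-ylmagnesium bromide 4 (not isolated), via cyclic alkenylmagnesium alkoxide 5 (not isolated)
Conditions: Mg, THF, rt; then 3 (0.4 equiv), CuI (15 mol %), Et2O/THF, −20 °C → rt; then I2, −78 → 0 °C
Reagents that add atoms: iodine, II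
Why: CuI-catalysed anti-carbomagnesiation of propargyl alcohol: after the first equivalent of 4 deprotonates the hydroxyl, the alkyl group enters at C4 and magnesium ends on C5 cis to CH2O in a five-membered chelate; iodinolysis with retention gives the (Z)-iodide, which fixes C15 cis to the future C6.

**Step 3**
Reactants: 6 (2Z)-3-iodo-2-(pent-3-yn-1-yl)prop-2-en-1-ol
Product: 7 tert-butyl{[(2Z)-3-iodo-2-(pent-3-yn-1-yl)prop-2-en-1-yl]oxy}dimethylsilane
Conditions: TBSCl, imidazole, DMF, 0 °C → rt
Reagents that add atoms: tert-butyldimethylsilyl chloride, CC(C)(C)[Si](C)(C)Cl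
Why: Imidazole-promoted silylation of a primary allylic alcohol; the alkenyl iodide is untouched.

**Step 4**
Reactants: 7 tert-butyl{[(2Z)-3-iodo-2-(pent-3-yn-1-yl)prop-2-en-1-yl]oxy}dimethylsilane
Product: 9 (2Z)-3-({[tert-butyl(dimethyl)silyl]oxy}methyl)oct-2-en-6-ynal, via (Z)-alkenyllithium 8 (not isolated)
Conditions: t-BuLi (2.1 equiv), Et2O, −78 °C; then DMF, −78 → −20 °C; aq NH4Cl
Reagents that add atoms: N,N-dimethylformamide, CN(C)C=O
Why: Iodine–lithium exchange with retention followed by Bouveault formylation; Et2O at −78 °C and immediate trapping suppress 1,4-migration of silicon from oxygen to carbon.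

**Step 5**
Reactants: 10 3-chloro-2-(chloromethyl)prop-1-ene; 11 (4-methoxyphenyl)methanol
Product: 12 1-({[2-(chloromethyl)prop-2-en-1-yl]oxy}methyl)-4-methoxybenzene
Conditions: NaH, Bu4NI (cat.), THF, 0 °C → rt; 10 in threefold excess
Reagents that add atoms: none
Why: Williamson etherification of an allylic chloride; the excess of 10 keeps the bis-ether low and is recovered by distillation.

**Step 6**
Reactants: 12 1-({[2-(chloromethyl)prop-2-en-1-yl]oxy}methyl)-4-methoxybenzene
Product: 14 3-{[(4-methoxyphenyl)methoxy]methyl}but-3-enoic acid, via allylmagnesium chloride 13 (not isolated)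
Conditions: Mg (excess), THF, 0 °C, slow addition; then CO2, −20 °C; aq HCl to pH 3
Reagents that add atoms: carbon dioxide, O=C=O
Why: Formation and carboxylation of an allylic Grignard reagent; both allyl termini are CH2 groups on the same carbon, so α and γ attack give the same β,γ-unsaturated acid, and no base is present to move the olefin.

**Step 7**
Reactants: 14 3-{[(4-methoxyphenyl)methoxy]methyl}but-3-enoic acid; 15 (4S)-4-benzyl-1,3-oxazolidin-2-one
Product: 17 (4S)-4-benzyl-3-(3-{[(4-methoxyphenyl)methoxy]methyl}but-3-enoyl)-1,3-oxazolidin-2-one, via mixed pivalic anhydride 16 (not isolated)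
Conditions: PivCl, Et3N, THF, −20 °C; then 15, LiCl, −20 °C → rt
Reagents that add atoms: none
Why: N-Acylation of the oxazolidinone through the mixed pivalic anhydride (LiCl/Et3N protocol); the low temperature keeps the β,γ-olefin out of conjugation.

**Step 8**
Reactants: 17 (4S)-4-benzyl-3-(3-{[(4-methoxyphenyl)methoxy]methyl}but-3-enoyl)-1,3-oxazolidin-2-one; 9 (2Z)-3-({[tert-butyl(dimethyl)silyl]oxy}methyl)oct-2-en-6-ynal
Product: 19 (4S)-4-benzyl-3-[(2S,3R,4Z)-5-({[tert-butyl(dimethyl)silyl]oxy}methyl)-3-hydroxy-2-{3-[(4-methoxyphenyl)methoxy]prop-1-en-2-yl}dec-4-en-8-ynoyl]-1,3-oxazolidin-2-one, via (Z)-dibutylboron dienolate 18 (not isolated)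
Conditions: Bu2BOTf, iPr2NEt, CH2Cl2, −78 → 0 °C; then 9, −78 → −10 °C; pH 7 buffer, MeOH, H2O2, 0 °C
Reagents that add atoms: none
Why: Evans syn aldol: soft enolisation at the doubly activated C7 methylene gives the (Z)-boron dienolate, which reacts at its α-carbon through a Zimmerman–Traxler chair on the face away from the benzyl group, setting C7 (S) and C6 (R) with the C6–O and C7–C11 bonds syn.

**Step 9**
Reactants: 19 Evans syn-aldol adduct (4Z,6R,7S)
Product: 20 (2S,3R,4Z)-5-({[tert-butyl(dimethyl)silyl]oxy}methyl)-3-hydroxy-N-methoxy-2-{3-[(4-methoxyphenyl)methoxy]prop-1-en-2-yl}-N-methyldec-4-en-8-ynamide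
Conditions: MeNH(OMe)·HCl, AlMe3, THF, −20 → 0 °C; aq KNaC4H4O6
Reagents that add atoms: N,O-dimethylhydroxylamine hydrochloride, CNOC.Cl
Why: Aluminium amide transamination to the Weinreb amide; the free β-hydroxyl forms an aluminium chelate that directs attack to the exocyclic carbonyl, and the weakly basic reagent leaves C7 alone.

**Step 10**
Reactants: 20 Weinreb amide (4Z,6R,7S)
Product: 21 (3S,4R,5Z)-6-({[tert-butyl(dimethyl)silyl]oxy}methyl)-1-chloro-4-hydroxy-3-{3-[(4-methoxyphenyl)methoxy]prop-1-en-2-yl}undec-5-en-9-yn-2-one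
Conditions: ClCH2I (3 equiv), MeLi·LiBr (3 equiv, slow addition), THF/Et2O, −78 °C; AcOH, −78 °C
Reagents that add atoms: chloroiodomethane, ClCI
Why: Homologation of a Weinreb amide with chloromethyllithium made in situ by iodine–lithium exchange; the chelated tetrahedral adduct survives until the cold acidic quench, so only one addition occurs, and the first equivalent of base is spent on the hydroxyl.

**Step 11**
Reactants: 21 chloromethyl ketone (4Z,6R,7S)
Product: 23 epoxy alcohol (4Z,6R,7S,8R): 24 without the silyl group on O6, via syn-chlorohydrin diol 22 (not isolated)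
Conditions: Et2BOMe, THF/MeOH (4:1), −78 °C; NaBH4, −78 °C; AcOH, evaporation from MeOH; then K2CO3, MeOH, 0 °C → rt
Reagents that add atoms: none
Why: Narasaka–Prasad reduction: hydride attacks the six-membered boron chelate of the β-hydroxy ketone axially and anti to the axial C7 substituent, giving the 1,3-syn diol (C8 R); carbonate then closes the epoxide by 3-exo displacement of chloride with C8 unchanged.

**Step 12**
Reactants: 23 epoxy alcohol (4Z,6R,7S,8R)
Product: 24 epoxy alkyne (4Z,6R,7R,8R): C8–C9 oxirane, C1≡C10 methyl alkyne, 6-OTIPS, 15-OTBS, 12-OPMB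
Conditions: TIPSOTf, 2,6-lutidine, CH2Cl2, −78 → −20 °C
Reagents that add atoms: triisopropylsilyl trifluoromethanesulfonate, CC(C)[Si](C(C)C)(C(C)C)OS(=O)(=O)C(F)(F)F
Why: Silylation of a hindered secondary allylic alcohol with a silyl triflate; the buffered, cold conditions leave the terminal epoxide intact.

**Step 13**
Reactants: 24 epoxy alkyne (4Z,6R,7R,8R)
Product: 25 (1(10)E,4Z,6R,7R,8S)-15-[(tert-butyldimethylsilyl)oxy]-12-[(4-methoxybenzyl)oxy]-6-[(triisopropylsilyl)oxy]germacra-1(10),4,11(13)-trien-8-ol
Conditions: Ni(cod)2 (20 mol %), PBu3 (40 mol %), Et3B (4 equiv), Et2O, 23 °C, 24 added over 12 h, final 0.005 M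
Reagents that add atoms: none
Why: Proposed new method: zerovalent nickel carrying PBu3 should bind the alkyne, open the epoxide at its unhindered terminal carbon C9 and form C9–C10 by syn addition across the alkyne, giving a six-membered oxanickelacycle with nickel on C1; Et3B then passes an ethyl group to nickel as the B–O bond forms, β-hydride elimination releases ethene, and C–H reductive elimination puts hydrogen on C1 with retention, so C9 and H are cis and the C1=C10 olefin is ring-trans by mechanism. The closest known reaction type is the nickel-catalysed reductive coupling of alkynes with terminal epoxides, which is established between two molecules and for five- and six-membered rings but not for a ten-membered ring. The ring closes in a ten-membered endo mode at the alkyne (both alkyne carbons become ring members), and the epoxide is opened at C9 so that C8 stays in the ring with its oxygen exocyclic. No stereocentre is formed; C8 keeps its configuration because its C–O bond is never broken, and C6 and C7 are untouched. The step needs bond formation at C10 and not at C1, which would give a nine-membered ring with an exocyclic ethylidene, and it needs cyclisation to beat oligomerisation. The first is favoured because the smaller alkyne substituent (methyl) normally ends up next to the new C–C bond; the second by slow addition at high dilution and by the turn that the C6/C7 branching and the cis-disposed C4 substituents impose on the chain. Silyl ethers, the PMB ether and both other olefins should be inert to Ni(cod)2/PBu3/Et3B.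

**Step 14**
Reactants: 25 ten-membered C8 alcohol (6R,7R,8S)
Product: 26 (1(10)E,4Z,6R,7R,8S)-15-[(tert-butyldimethylsilyl)oxy]-6-[(triisopropylsilyl)oxy]germacra-1(10),4,11(13)-triene-8,12-diol
Conditions: DDQ, CH2Cl2/pH 7 buffer (10:1), 0 °C
Reagents that add atoms: none
Why: Oxidative cleavage of the PMB ether (hydride abstraction, hydrolysis of the oxocarbenium ion); the wet buffered medium prevents acetal formation with O8, and silyl ethers are stable.

**Step 15**
Reactants: 26 8,12-diol (6R,7R,8S)
Product: 29 (1(10)E,4Z,6R,7R,8S)-15-[(tert-butyldimethylsilyl)oxy]-6-[(triisopropylsilyl)oxy]germacra-1(10),4,11(13)-trien-12,8-olide, via hydroxy enal 27 (not isolated), via lactol 28 (not isolated)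
Conditions: MnO2 (activated, excess), CH2Cl2, rt
Reagents that add atoms: none
Why: Oxidative lactonisation of a 2-methylene-1,4-diol: MnO2 oxidises only the primary allylic alcohol, the enal is trapped by O8 as the lactol, and this is oxidised again to the lactone; O8 is not allylic and O6 and O15 are silylated.

**Step 16**
Reactants: 29 silylated α-methylene lactone (6R,7R,8S)
Product: 30 (1(10)E,4Z,6R,7R,8S)-15-hydroxy-6-[(triisopropylsilyl)oxy]germacra-1(10),4,11(13)-trien-12,8-olide
Conditions: HF·pyridine, pyridine, THF, 0 °C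
Reagents that add atoms: none
Why: Selective desilylation: a primary allylic TBS ether is cleaved by buffered HF far faster than a hindered secondary TIPS ether, and the lactone tolerates the weakly acidic medium.

**Step 17**
Reactants: 31 {[tert-butyl(dimethyl)silyl]oxy}acetaldehyde; 32 ethyl 2-(triphenylphosphoranylidene)propanoate
Product: 33 ethyl (2E)-4-{[tert-butyl(dimethyl)silyl]oxy}-2-methylbut-2-enoate
Conditions: CH2Cl2, rt
Reagents that add atoms: none
Why: Wittig olefination with a stabilised α-branched ylide, which gives the E-trisubstituted enoate under thermodynamic control.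

**Step 18**
Reactants: 33 ethyl (2E)-4-{[tert-butyl(dimethyl)silyl]oxy}-2-methylbut-2-enoate
Product: 34 (2E)-4-{[tert-butyl(dimethyl)silyl]oxy}-2-methylbut-2-enoic acid
Conditions: LiOH, THF/MeOH/H2O, 0 °C → rt; 0.5 M HCl to pH 4, 0 °C
Reagents that add atoms: lithium hydroxide, [Li+].[OH-]
Why: Saponification of a conjugated ester; the primary silyl ether survives the short cold acidification.

**Step 19**
Reactants: 30 C15 alcohol (6R,7R,8S); 34 (2E)-4-{[tert-butyl(dimethyl)silyl]oxy}-2-methylbut-2-enoic acid
Product: 35 (1(10)E,4Z,6R,7R,8S)-15-{[(2E)-4-{[tert-butyl(dimethyl)silyl]oxy}-2-methylbut-2-enoyl]oxy}-6-[(triisopropylsilyl)oxy]germacra-1(10),4,11(13)-trien-12,8-olide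
Conditions: EDC·HCl, DMAP, CH2Cl2, 0 °C → rt
Reagents that add atoms: none
Why: Steglich esterification of the only free hydroxyl; the mild carbodiimide conditions leave the α-methylene lactone and the enoate geometry unchanged.

**Step 20**
Reactants: 35 bis-silyl ether of the target (6R,7R,8S)
Product: 36 (1(10)E,4Z,6R,7S,8S)-6-hydroxy-15-{[(2E)-4-hydroxy-2-methylbut-2-enoyl]oxy}germacra-1(10),4,11(13)-trien-12,8-olide (CNP0326626.1)
Conditions: HF·pyridine, pyridine, THF, 0 °C → rt
Reagents that add atoms: none
Why: Fluoride-mediated removal of both silyl ethers under buffered, non-basic conditions, which avoids Michael addition to the lactone and translactonisation to O6; no stereocentre is touched.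

## Compound list

1 | pent-3-yn-1-ol | CC#CCCO | starting material
2 | 5-bromopent-2-yne | CC#CCCBr | intermediate
3 | prop-2-yn-1-ol | C#CCO | starting material
4 | pent-3-yn-1-ylmagnesium bromide | CC#CCC[Mg]Br | intermediate
5 | cyclic alkenylmagnesium alkoxide (4-(pent-3-yn-1-yl)-2,5-dihydro-1,2-oxamagnesole) | CC#CCCC1=C[Mg]OC1 | intermediate
6 | (2Z)-3-iodo-2-(pent-3-yn-1-yl)prop-2-en-1-ol | OC/C(CCC#CC)=C\I | intermediate
7 | tert-butyl{[(2Z)-3-iodo-2-(pent-3-yn-1-yl)prop-2-en-1-yl]oxy}dimethylsilane | CC(C)(C)[Si](C)(C)OC/C(CCC#CC)=C\I | intermediate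
8 | [(1Z)-2-({[tert-butyl(dimethyl)silyl]oxy}methyl)hept-1-en-5-yn-1-yl]lithium | CC(C)(C)[Si](C)(C)OC/C(CCC#CC)=C\[Li] | intermediate
9 | (2Z)-3-({[tert-butyl(dimethyl)silyl]oxy}methyl)oct-2-en-6-ynal | CC(C)(C)[Si](C)(C)OC/C(CCC#CC)=C\C=O | intermediate
10 | 3-chloro-2-(chloromethyl)prop-1-ene | C=C(CCl)CCl | starting material
11 | (4-methoxyphenyl)methanol | COc1ccc(CO)cc1 | starting material
12 | 1-({[2-(chloromethyl)prop-2-en-1-yl]oxy}methyl)-4-methoxybenzene | C=C(CCl)COCc1ccc(OC)cc1 | intermediate
13 | (2-{[(4-methoxyphenyl)methoxy]methyl}prop-2-en-1-yl)magnesium chloride | C=C(C[Mg]Cl)COCc1ccc(OC)cc1 | intermediate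
14 | 3-{[(4-methoxyphenyl)methoxy]methyl}but-3-enoic acid | C=C(CC(=O)O)COCc1ccc(OC)cc1 | intermediate
15 | (4S)-4-benzyl-1,3-oxazolidin-2-one | O=C1N[C@@H](Cc2ccccc2)CO1 | starting material
16 | mixed pivalic anhydride of 14 | CC(C)(C)C(=O)OC(=O)CC(=C)COCc1ccc(OC)cc1 | intermediate
17 | (4S)-4-benzyl-3-(3-{[(4-methoxyphenyl)methoxy]methyl}but-3-enoyl)-1,3-oxazolidin-2-one | C=C(CC(=O)N1[C@@H](Cc2ccccc2)COC1=O)COCc1ccc(OC)cc1 | intermediate
18 | (Z)-dibutylboron dienolate of 17 | CCCCB(CCCC)O/C(=C\C(=C)COCc1ccc(OC)cc1)N1[C@@H](Cc2ccccc2)COC1=O | intermediate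
19 | (4S)-4-benzyl-3-[(2S,3R,4Z)-5-({[tert-butyl(dimethyl)silyl]oxy}methyl)-3-hydroxy-2-{3-[(4-methoxyphenyl)methoxy]prop-1-en-2-yl}dec-4-en-8-ynoyl]-1,3-oxazolidin-2-one | CC#CCC/C(CO[Si](C)(C)C(C)(C)C)=C/[C@@H](O)[C@H](C(=C)COCc1ccc(OC)cc1)C(=O)N1[C@@H](Cc2ccccc2)COC1=O | intermediate
20 | (2S,3R,4Z)-5-({[tert-butyl(dimethyl)silyl]oxy}methyl)-3-hydroxy-N-methoxy-2-{3-[(4-methoxyphenyl)methoxy]prop-1-en-2-yl}-N-methyldec-4-en-8-ynamide | CC#CCC/C(CO[Si](C)(C)C(C)(C)C)=C/[C@@H](O)[C@H](C(=C)COCc1ccc(OC)cc1)C(=O)N(C)OC | intermediate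
21 | (3S,4R,5Z)-6-({[tert-butyl(dimethyl)silyl]oxy}methyl)-1-chloro-4-hydroxy-3-{3-[(4-methoxyphenyl)methoxy]prop-1-en-2-yl}undec-5-en-9-yn-2-one | CC#CCC/C(CO[Si](C)(C)C(C)(C)C)=C/[C@@H](O)[C@H](C(=C)COCc1ccc(OC)cc1)C(=O)CCl | intermediate
22 | (2R,3S,4R,5Z)-6-({[tert-butyl(dimethyl)silyl]oxy}methyl)-1-chloro-3-{3-[(4-methoxyphenyl)methoxy]prop-1-en-2-yl}undec-5-en-9-yne-2,4-diol | CC#CCC/C(CO[Si](C)(C)C(C)(C)C)=C/[C@@H](O)[C@H](C(=C)COCc1ccc(OC)cc1)[C@@H](O)CCl | intermediate
23 | epoxy alcohol (4Z,6R,7S,8R): C8–C9 oxirane, free 6-OH, 15-OTBS, 12-OPMB, C1≡C10 methyl alkyne | CC#CCC/C(CO[Si](C)(C)C(C)(C)C)=C/[C@@H](O)[C@H](C(=C)COCc1ccc(OC)cc1)[C@@H]2CO2 | intermediate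
24 | epoxy alkyne (4Z,6R,7R,8R): C8–C9 oxirane, 6-OTIPS, 15-OTBS, 12-OPMB, C1≡C10 methyl alkyne | CC#CCC/C(CO[Si](C)(C)C(C)(C)C)=C/[C@@H](O[Si](C(C)C)(C(C)C)C(C)C)[C@H](C(=C)COCc1ccc(OC)cc1)[C@@H]2CO2 | intermediate
25 | (1(10)E,4Z,6R,7R,8S)-15-[(tert-butyldimethylsilyl)oxy]-12-[(4-methoxybenzyl)oxy]-6-[(triisopropylsilyl)oxy]germacra-1(10),4,11(13)-trien-8-ol | C=C(COCc1ccc(OC)cc1)[C@@H]2[C@@H](O)C/C(C)=C/CC/C(CO[Si](C)(C)C(C)(C)C)=C/[C@H]2O[Si](C(C)C)(C(C)C)C(C)C | intermediate
26 | (1(10)E,4Z,6R,7R,8S)-15-[(tert-butyldimethylsilyl)oxy]-6-[(triisopropylsilyl)oxy]germacra-1(10),4,11(13)-triene-8,12-diol | C=C(CO)[C@@H]2[C@@H](O)C/C(C)=C/CC/C(CO[Si](C)(C)C(C)(C)C)=C/[C@H]2O[Si](C(C)C)(C(C)C)C(C)C | intermediate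
27 | (1(10)E,4Z,6R,7R,8S)-15-[(tert-butyldimethylsilyl)oxy]-8-hydroxy-6-[(triisopropylsilyl)oxy]germacra-1(10),4,11(13)-trien-12-al | C=C(C=O)[C@@H]2[C@@H](O)C/C(C)=C/CC/C(CO[Si](C)(C)C(C)(C)C)=C/[C@H]2O[Si](C(C)C)(C(C)C)C(C)C | intermediate
28 | 12-hydroxy-12,8-lactol of 27 (C12 epimers) | C=C1C(O)O[C@H]2C/C(C)=C/CC/C(CO[Si](C)(C)C(C)(C)C)=C/[C@@H](O[Si](C(C)C)(C(C)C)C(C)C)[C@H]12 | intermediate
29 | (1(10)E,4Z,6R,7R,8S)-15-[(tert-butyldimethylsilyl)oxy]-6-[(triisopropylsilyl)oxy]germacra-1(10),4,11(13)-trien-12,8-olide | C=C1C(=O)O[C@H]2C/C(C)=C/CC/C(CO[Si](C)(C)C(C)(C)C)=C/[C@@H](O[Si](C(C)C)(C(C)C)C(C)C)[C@H]12 | intermediate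
30 | (1(10)E,4Z,6R,7R,8S)-15-hydroxy-6-[(triisopropylsilyl)oxy]germacra-1(10),4,11(13)-trien-12,8-olide | C=C1C(=O)O[C@H]2C/C(C)=C/CC/C(CO)=C/[C@@H](O[Si](C(C)C)(C(C)C)C(C)C)[C@H]12 | intermediate
31 | {[tert-butyl(dimethyl)silyl]oxy}acetaldehyde | CC(C)(C)[Si](C)(C)OCC=O | starting material
32 | ethyl 2-(triphenylphosphoranylidene)propanoate | CCOC(=O)C(C)=P(c1ccccc1)(c1ccccc1)c1ccccc1 | starting material
33 | ethyl (2E)-4-{[tert-butyl(dimethyl)silyl]oxy}-2-methylbut-2-enoate | CCOC(=O)/C(C)=C/CO[Si](C)(C)C(C)(C)C | intermediate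
34 | (2E)-4-{[tert-butyl(dimethyl)silyl]oxy}-2-methylbut-2-enoic acid | OC(=O)/C(C)=C/CO[Si](C)(C)C(C)(C)C | intermediate
35 | (1(10)E,4Z,6R,7R,8S)-15-{[(2E)-4-{[tert-butyl(dimethyl)silyl]oxy}-2-methylbut-2-enoyl]oxy}-6-[(triisopropylsilyl)oxy]germacra-1(10),4,11(13)-trien-12,8-olide | C=C1C(=O)O[C@H]2C/C(C)=C/CC/C(COC(=O)/C(C)=C/CO[Si](C)(C)C(C)(C)C)=C/[C@@H](O[Si](C(C)C)(C(C)C)C(C)C)[C@H]12 | intermediate
36 | (1(10)E,4Z,6R,7S,8S)-6-hydroxy-15-{[(2E)-4-hydroxy-2-methylbut-2-enoyl]oxy}germacra-1(10),4,11(13)-trien-12,8-olide (CNP0326626.1) | C=C1C(=O)O[C@H]2C/C(C)=C/CC/C(COC(=O)/C(C)=C/CO)=C/[C@@H](O)[C@H]12 | target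

## Step count and least certain steps

Total: 20 steps. Longest linear sequence: 15 steps (1–4, 8–16, 19, 20).

**Step 13 (key step; the only step carrying the new-method label).**
- What may go wrong: intermolecular coupling and oligomerisation may outrun ring closure, because the oxanickelacycle must span a trans-cyclodecene. Bond formation may occur at C1 (exo closure to a nine-membered ring). The catalyst may also simply isomerise or reduce the epoxide.
- Fallback (from 24, back at 25; known reactions only):
 - Hydrolyse the epoxide of 24 with water and the matched enantiomer of (salen)Co(OAc) (trivalent cobalt) to the 8,9-diol F1.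
 - Silylate both hydroxyls (Et3SiCl, imidazole) to the bis(triethylsilyl) ether F2.
 - Hydrozirconate with Cp2Zr(H)Cl under equilibrating conditions and iodinate to the (E)-C10 alkenyl iodide F3.
 - Apply Swern conditions, which cleave and oxidise a primary triethylsilyl ether selectively, to reach the C9 aldehyde F4.
 - Close the ring between C10 and C9 with CrCl2 and catalytic NiCl2 (DMSO/THF, high dilution; Nozaki–Hiyama–Kishi) to the ten-membered C9 allylic alcohol F5; either C9 epimer serves.
 - Free the 8,9-diol F6 with PPTS in methanol, and convert it with 1,1'-carbonyldiimidazole into the cyclic carbonate F7.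
 - Treat F7 with Pd2(dba)3, PBu3, formic acid and triethylamine: ionisation of the allylic C9–O bond and hydride delivery to C9 would release CO2 and the C8 hydroxyl and give 25.

**Step 2.**
- What may go wrong: carbometalation with a primary alkyl Grignard reagent may be slow and incomplete. Wurtz coupling while 4 is formed and protonation of 5 before iodinolysis would lower the yield, and 2.5 equivalents of 4 are consumed.
- Fallback (from 3 with reagent 4, back at 9): silylate 3 (TBSCl, imidazole) to the propargyl silyl ether F8 and carboxylate it (n-BuLi, ClCO2Me) to the ynoate F9. Add the organocopper reagent from 4 and CuBr·SMe2 at −78 °C in a syn sense to give the (Z)-enoate F10. Reduce with iBu2AlH to the allylic alcohol F11 and oxidise with MnO2 to 9.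

**Step 10.**
- What may go wrong: the organolithium may deprotonate C7, which is allylic and α to the amide, causing epimerisation or migration of the C11 olefin into conjugation. Retro-aldol cleavage of the lithium aldolate and a second addition are further risks.
- Fallback (from 20, back at 24): silylate 20 (TIPSOTf, 2,6-lutidine) to the silyl ether F12, and reduce with iBu2AlH at −78 °C to the aldehyde F13. Treat F13 at once with dimethylsulfonium methylide (Me3S I, KN(SiMe3)2) to give 24 together with its C8 epimer F14. Hydrolytic kinetic resolution with the (salen)Co(OAc) enantiomer matched to F14 would convert F14 into the diol F15 and leave 24.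

**Step 15.**
- What may go wrong: oxidation may stall at the lactol stage, or the polar diol may be lost on the large excess of oxidant.
- Fallback (from 26, back at 29): stop the MnO2 oxidation at the 27/28 mixture, oxidise it with NaClO2, NaH2PO4 and 2-methylbut-2-ene to the hydroxy acid F16, and close the lactone with EDC·HCl and DMAP to 29.

**Step 20.**
- What may go wrong: cleavage of the hindered secondary TIPS ether may be slow, and prolonged exposure to acidic fluoride may then cause transannular cyclisation of the 1(10),4-diene, loss of the allylic ester or translactonisation to O6.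
- Fallback (from 30, back at 36): remove the C6 silyl group before the ester is present (HF·pyridine, longer time) to give the 6,15-diol F17. Acylate the primary allylic hydroxyl selectively with 34 (EDC·HCl, DMAP, −20 °C) to the monoester F18, and remove the remaining primary silyl ether under much milder conditions (HF·pyridine/pyridine, 0 °C) to give 36.

## Further compounds

F1 | step 13 | 8,9-diol from 24 (4Z,6R,7R,8R) | CC#CCC/C(CO[Si](C)(C)C(C)(C)C)=C/[C@@H](O[Si](C(C)C)(C(C)C)C(C)C)[C@H](C(=C)COCc1ccc(OC)cc1)[C@@H](O)CO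
F2 | step 13 | 8,9-bis(triethylsilyl) ether of F1 | CC#CCC/C(CO[Si](C)(C)C(C)(C)C)=C/[C@@H](O[Si](C(C)C)(C(C)C)C(C)C)[C@H](C(=C)COCc1ccc(OC)cc1)[C@@H](O[Si](CC)(CC)CC)CO[Si](CC)(CC)CC
F3 | step 13 | (1(10)E)-10-iodo alkene from F2 | I/C(C)=C/CC/C(CO[Si](C)(C)C(C)(C)C)=C/[C@@H](O[Si](C(C)C)(C(C)C)C(C)C)[C@H](C(=C)COCc1ccc(OC)cc1)[C@@H](O[Si](CC)(CC)CC)CO[Si](CC)(CC)CC
F4 | step 13 | C9 aldehyde with 8-O-triethylsilyl group and C10 alkenyl iodide | I/C(C)=C/CC/C(CO[Si](C)(C)C(C)(C)C)=C/[C@@H](O[Si](C(C)C)(C(C)C)C(C)C)[C@H](C(=C)COCc1ccc(OC)cc1)[C@@H](O[Si](CC)(CC)CC)C=O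
F5 | step 13 | ten-membered 9-hydroxy-8-(triethylsilyloxy) ring compound (C9 epimers) | C=C(COCc1ccc(OC)cc1)[C@@H]2[C@@H](O[Si](CC)(CC)CC)C(O)/C(C)=C/CC/C(CO[Si](C)(C)C(C)(C)C)=C/[C@H]2O[Si](C(C)C)(C(C)C)C(C)C
F6 | step 13 | ten-membered 8,9-diol (C9 epimers) | C=C(COCc1ccc(OC)cc1)[C@@H]2[C@@H](O)C(O)/C(C)=C/CC/C(CO[Si](C)(C)C(C)(C)C)=C/[C@H]2O[Si](C(C)C)(C(C)C)C(C)C
F7 | step 13 | 8,9-cyclic carbonate of F6 | C=C(COCc1ccc(OC)cc1)[C@@H]2[C@H]3OC(=O)OC3/C(C)=C/CC/C(CO[Si](C)(C)C(C)(C)C)=C/[C@H]2O[Si](C(C)C)(C(C)C)C(C)C
F8 | step 2 | tert-butyldimethyl(prop-2-yn-1-yloxy)silane | C#CCO[Si](C)(C)C(C)(C)C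
F9 | step 2 | methyl 4-{[tert-butyl(dimethyl)silyl]oxy}but-2-ynoate | COC(=O)C#CCO[Si](C)(C)C(C)(C)C
F10 | step 2 | methyl (2Z)-3-({[tert-butyl(dimethyl)silyl]oxy}methyl)oct-2-en-6-ynoate | CC(C)(C)[Si](C)(C)OC/C(CCC#CC)=C\C(=O)OC
F11 | step 2 | (2Z)-3-({[tert-butyl(dimethyl)silyl]oxy}methyl)oct-2-en-6-yn-1-ol | CC(C)(C)[Si](C)(C)OC/C(CCC#CC)=C\CO
F12 | step 10 | 6-O-triisopropylsilyl ether of 20 | CC#CCC/C(CO[Si](C)(C)C(C)(C)C)=C/[C@@H](O[Si](C(C)C)(C(C)C)C(C)C)[C@H](C(=C)COCc1ccc(OC)cc1)C(=O)N(C)OC
F13 | step 10 | C8 aldehyde from F12 | CC#CCC/C(CO[Si](C)(C)C(C)(C)C)=C/[C@@H](O[Si](C(C)C)(C(C)C)C(C)C)[C@H](C(=C)COCc1ccc(OC)cc1)C=O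
F14 | step 10 | C8 epimer of 24 | CC#CCC/C(CO[Si](C)(C)C(C)(C)C)=C/[C@@H](O[Si](C(C)C)(C(C)C)C(C)C)[C@H](C(=C)COCc1ccc(OC)cc1)[C@H]2CO2
F15 | step 10 | 8,9-diol from F14 (C8 epimer of F1) | CC#CCC/C(CO[Si](C)(C)C(C)(C)C)=C/[C@@H](O[Si](C(C)C)(C(C)C)C(C)C)[C@H](C(=C)COCc1ccc(OC)cc1)[C@H](O)CO
F16 | step 15 | 8-hydroxy-12-oic acid from 27 | C=C(C(=O)O)[C@@H]2[C@@H](O)C/C(C)=C/CC/C(CO[Si](C)(C)C(C)(C)C)=C/[C@H]2O[Si](C(C)C)(C(C)C)C(C)C
F17 | step 20 | (1(10)E,4Z,6R,7S,8S)-6,15-dihydroxygermacra-1(10),4,11(13)-trien-12,8-olide | C=C1C(=O)O[C@H]2C/C(C)=C/CC/C(CO)=C/[C@@H](O)[C@H]12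
F18 | step 20 | 15-O-[(2E)-4-{[tert-butyl(dimethyl)silyl]oxy}-2-methylbut-2-enoyl] derivative of F17 | C=C1C(=O)O[C@H]2C/C(C)=C/CC/C(COC(=O)/C(C)=C/CO[Si](C)(C)C(C)(C)C)=C/[C@@H](O)[C@H]12
A1 | alternative 1 | allenyl aldehyde (C8 aldehyde, C7=C11=C13 allene, 6-OTIPS, 15-OTBS) | O=CC/C(C)=C/CC/C(CO[Si](C)(C)C(C)(C)C)=C/[C@@H](O[Si](C(C)C)(C(C)C)C(C)C)C=C=C
A2 | alternative 1 | 6-O-triisopropylsilyl-15-O-tert-butyldimethylsilyl germacranolide (identical with 29) | C=C1C(=O)O[C@H]2C/C(C)=C/CC/C(CO[Si](C)(C)C(C)(C)C)=C/[C@@H](O[Si](C(C)C)(C(C)C)C(C)C)[C@H]12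
A3 | alternative 2 | thirteen-membered propargylic allylic ether (O between C6 and C13, 8-OPMB, 12-OPMB) | O1CC#CCC/C=C(C)/C[C@H](OCc2ccc(OC)cc2)/C=C(COCc2ccc(OC)cc2)/C1
A4 | alternative 2 | ten-membered enynol (6-OH, C7 alkenyl group, 8-OPMB) | C=C(COCc2ccc(OC)cc2)[C@@H]1[C@@H](OCc3ccc(OC)cc3)C/C(C)=C/CCC#C[C@H]1O
A5 | alternative 3 | trans-lactone with C6 aldehyde and C5 alkenyl iodide (15-OPMB) | O=C1O[C@@H](C/C(C)=C/CC/C(COCc2ccc(OC)cc2)=C/I)[C@H](C=O)C1
A6 | alternative 3 | ten-membered C6 carbinol fused to the saturated 8,12-lactone (15-OPMB) | O=C1O[C@H]2C/C(C)=C/CC/C(COCc3ccc(OC)cc3)=C/[C@@H](O)[C@@H]2C1
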